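In the first 20.0 min, target climbs in Thursday's, Monday's and Tuesday's runs to near 17.2% of the starting material charged, and then the readings sag. The next flask has to be stopped at some time, so we need to know what waiting costs.

| flask | starting material | second substrate | free catalyst | remark | time |
|---|---|---|---|---|---|
| Thursday's | 0.067 M | 0.10 M | 16 mM | run made earlier |  |
| Monday's | 0.15 M | 0.10 M | 16 mM | run made earlier |  |
| Tuesday's | 0.10 M | 0.20 M | 16 mM | run made earlier |  |
| flask | 0.10 M | 0.100 M | 16 mM |  | 50 min |

- Thursday's (time / min: target / %): 4.00: 10.3; 6.00: 14.0; 10.0: 16.7; 12.0: 16.8; 20.0: 16.7; 30.0: 16.8; 40.0: 15.8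
- Monday's (time / min: target / %): 4.00: 11.3; 6.00: 13.2; 10.0: 16.2; 12.0: 17.3; 20.0: 17.8; 30.0: 17.7; 40.0: 16.1
- Tuesday's (time / min: target / %): 4.00: 11.0; 8.00: 15.0; 12.0: 16.9; 25.0: 16.4; 40.0: 16.2

(each reading ± 0.5 percentage points)

* time up to 50 min at which target stands highest
* the amount of target, in percent of the starting material charged, at that time
* the first time at which target reaches 8.7%, in the same percent, in min

- the earlier runs were read with a standard deviation of 0.5 percentage points
- candidate steps: starting material + free catalyst <-> catalyst intermediate A; catalyst intermediate A <-> free catalyst + target; second substrate + free catalyst <-> catalyst intermediate B; catalyst intermediate B -> free catalyst + second product; free catalyst + target -> free catalyst + over-reaction product; 2 free catalyst <-> resting dimer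

We treat the sag apart from the rise as a pseudo-first-order loss, d[target]/dt = −k[target]. This integrates to an exponential decay from the top. We call k the sag constant, the fractional loss of target per minute after the top.

From a reading near the top of each run to its reading at 40.0 min, the logarithm of the ratio over the time between gives 0.00219 min⁻¹ on Thursday's, 0.00502 min⁻¹ on Monday's and 0.00151 min⁻¹ on Tuesday's. The drops behind these values are 1 percentage point, 1.7 points and 0.7 points, against a scatter of 0.5 points on each reading, so we take the mean as a reading: 0.00291 min⁻¹, a time constant of 344 min, much longer than the 20.0 min within which the rise is over.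

Waiting from 20.0 min to 50 min in the asked flask then costs 1.4 points, against a scatter of 0.5 points. So we charge the flask as asked, stop it near 20.0 min and do not chase the peak to the minute.

The forecast gives 17% at 18 min, with 8.7% reached at 2.9 min, and says “The peak is therefore broad”.

The flask gives 17.3% at 17.8 min, and 8.7% at 2.63 min.

    starting material + free catalyst ⇌ catalyst intermediate A (K = 3.30 M⁻¹, k = 1.20 M⁻¹ s⁻¹)
    catalyst intermediate A ⇌ free catalyst + target (K = 0.0770 M, k = 0.0416 s⁻¹)
    second substrate + free catalyst ⇌ catalyst intermediate B (K = 3.60 M⁻¹, k = 9.05 M⁻¹ s⁻¹)
    catalyst intermediate B → free catalyst + second product (k = 0.229 s⁻¹)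
    free catalyst + target → free catalyst + over-reaction product (k = 0.0562 M⁻¹ s⁻¹)
    2 free catalyst ⇌ resting dimer (K = 116 M⁻¹, k = 2.00 M⁻¹ s⁻¹)

In this flask, second substrate fell to 25.4% of its charge by 5.00 min and 0.820% by 17.9 min, while target rose to its top. After that, with resting dimer, the resting state, holding 52.8% of the catalyst charged, over-reaction product grew from 5.00% at 17.9 min to 15.9% at 50.0 min. The sag constant, started from the flask's top, gives 15.8% at 50 min, and the flask holds 15.6%. For the same flask read at 80 min, it gives 14.4%, and the computed amount is 13.9%.

Readings and results were computed with made-up constants; the scatter is artificial.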